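Late in the run the solid reagent will have dissolved, its charge of 0.0600 M being smaller than the solubility of 0.078 M. What is asked comes at 10% conversion, so watch the first seconds.

starting material 0.10 M; second substrate 0.100 M; solid reagent 0.0600 M; free catalyst 66 µM

- apparent order in free catalyst when 10% of the starting material are converted (percent change of the rate of making target for one percent more free catalyst charged)

    starting material + free catalyst ⇌ catalyst intermediate A (K1 = 4.3 M⁻¹, k1 = 160 M⁻¹ s⁻¹)
    second substrate + free catalyst ⇌ catalyst intermediate B (K2 = 11 M⁻¹, k2 = 250 M⁻¹ s⁻¹)
    partner + catalyst intermediate B → free catalyst + second product (k3 = 71 M⁻¹ s⁻¹)
    2 starting material → homo dimer (k4 = 0.098 M⁻¹ s⁻¹)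
    solid reagent ⇌ partner, rate k5*(cs5 - [partner]) while solid is left; crystals form when [partner] > cs5 (cs5 = 0.078 M, k5 = 0.0059 s⁻¹)
    partner + catalyst intermediate A → free catalyst + target (k6 = 790 M⁻¹ s⁻¹)

- a species is counted by the starting material in it: one homo dimer counts as two
- a step written with two of one species runs at k times the square of its concentration and takes two of it each time
- given per volume of solution although it is solid: solid reagent
- at the start none of the solid reagent is in solution
- charge of starting material (flask): 0.10 M

My ledger follows the solid reagent, the limiting reagent by charge. First comes the clock. Homo dimer formation by itself takes 0.0945 min to reach 10%. The catalyst can hold at most 0.0660% of the starting material at once.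

Binding is quick. Free catalyst meets starting material once in 0.0625 s, far shorter than that clock. So I treat binding as equilibrated. That puts 15.6% of the catalyst charge in catalyst intermediate A and 44.2% in catalyst intermediate B.

Now the quantity to carry: the partner lifetime, the time a partner lasts against both intermediates together, 1.64 min. The clock is much shorter. So partner builds almost linearly, and 4.35% of the solid charge dissolves. Of that, a fraction 2.89% is spent.

| Entry at 10% conversion | Fraction of solid charge |
|---|---|
| To target | 0.100% |
| To second product | 0.0255% |
| Partner in solution | 4.22% |

The books close on the dissolved fraction. Catalyst intermediate A grows with the catalyst charge, while the spent fraction takes a little back, so my order is 0.971.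

The forecast gives 0.965, with a range of 0.93 to 0.99. Its ground is that “the target rate is essentially proportional to pre-equilibrated intermediate A and hence to the catalyst charged”. Its value lies slightly below mine.

The simulation gives 0.97. That conversion of 10% comes at 0.0938 min. Now use the lifetime late in the run. The solid reagent reads 0% at 4.00 min. The intermediates in the flask then give a partner lifetime of 5.53 min, and at 8.00 min they give 6.64 min. Between those times the partner falls from 0.0341 M to 0.0177 M, which reads as a decay time of 6.13 min.

(The constants used here were chosen freely; what happens was integrated by code.)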